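Read the split first.

| flask | substrate | first nucleophile | solid second nucleophile | remark | time |
|---|---|---|---|---|---|
| ash | 0.050 M | 1.5 equiv | 3 equiv | run made earlier |  |
| larch | 0.025 M | 1.5 equiv | 3 equiv | run made earlier |  |
| noon | 0.050 M | 1.50 equiv | 3.00 equiv | everything together at the start | 8.0 d |
| dusk | 0.050 M (in portions, 4, over 5.0 d) | 1.50 equiv | 3.00 equiv | first portion at the start, last at 5.0 d | 8.0 d |
| summer | 0.050 M (fed, over 5.0 d) | 1.50 equiv | 3.00 equiv | all else is in the flask from the start; the feed brings no volume worth counting | 8.0 d |
| dawn | 0.050 M | 1.50 equiv (fed, over 5.0 d) | 3.00 equiv | all else is in the flask from the start; the feed brings no volume worth counting | 8.0 d |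

ash run (percent of the substrate charged)

| time / d | solvolysis product / % | target / % |
|---|---|---|
| 0.500 | 11 | 25 |
| 1.67 | 25 | 52 |
| 3.00 | 28 | 60 |
| 4.00 | 27 | 62 |
| 6.00 | 30 | 67 |
| 8.00 | 33 | 68 |

larch run (percent of the substrate charged)

| time / h | solvolysis product / % | target / % |
|---|---|---|
| 3.00 | 1 | 4 |
| 6.00 | 12 | 12 |
| 10.0 | 16 | 19 |
| 12.0 | 22 | 21 |
| 15.0 | 20 | 22 |
| 20.0 | 26 | 29 |

(standard deviation of a reading: 2 percentage points)

- the earlier runs were read with a standard deviation of 2 percentage points
- at the start none of the solid second nucleophile is in solution
- a reading or a percentage of target counts all its forms, free or not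

- the flask that comes out highest in amount of solvolysis product, in percent of the substrate charged, or "all alike" when all lie within 1.5 percentage points (noon / dusk / summer / dawn / all alike)
- solvolysis product at the end, in percent of the substrate charged, noon
- solvolysis product at the end, in percent of the substrate charged, dusk
- solvolysis product at the end, in percent of the substrate charged, summer
- solvolysis product at the end, in percent of the substrate charged, dawn

Noon repeated the ash recipe, so I expected its solvolysis product near the 33 % that ash showed at 8.00 d. But the split moved with concentration. At 1.67 d ash held 52 % target against 25 % solvolysis product, while larch, at half the substrate and so half the first nucleophile, held 29 % against 26 % at 20.0 h.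

So I took the first nucleophile midway through what the target had used and reckoned from ash 0.0298 M for the half-split concentration, the concentration of first nucleophile at which target and solvolysis product form equally. It is a selectivity factor in concentration units. Larch read 0.0304 M, from a different concentration, so I kept it.

The summed products of ash at 0.500 d read a substrate half-life of 0.777 d. Dawn was the flask to reckon: its first nucleophile came at 0.0150 M d⁻¹, so by that half-life it had received 0.0116 M, less than the half-split concentration, before counting what capture used. The half-split concentration divided by itself plus that amount gave me a solvolysis share at that one moment of 71.9 %, with target and solvolysis product the only two outlets counted, and I let that moment stand for the dawn run.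

The forecast said noon 33 %, dusk 32 %, summer 32 % and dawn 72 %, highest dawn: “Starving the first nucleophile in dawn sends most material to solvolysis”.

The flasks gave noon 31.7 %, dusk 29.7 %, summer 30.0 % and dawn 71.2 %, highest dawn.

    substrate → intermediate (k = 0.0390 h⁻¹)
    first nucleophile + intermediate → target (k = 100 M⁻¹ h⁻¹)
    second nucleophile + intermediate → other capture product (k = 370 M⁻¹ h⁻¹)
    intermediate → solvolysis product (k = 2.80 h⁻¹)
    crystals ⇌ target, rate k5*(cs5 - [target]) while solid is left; crystals form when [target] > cs5 (solubility = 24.0 mM, k = 4.00 h⁻¹)
    intermediate → side product (k = 0.0570 h⁻¹)
    solid second nucleophile ⇌ second nucleophile, rate k7*(cs7 - [second nucleophile]) while solid is left; crystals form when [second nucleophile] > cs7 (solubility = 5.00 mM, k = 0.00840 h⁻¹)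

Dawn's 71.2 % was an amount at the end, my 71.9 % a share at one moment. The neighbour was dawn with 6.00 equiv of first nucleophile, still fed over 5.0 d. Its feed ran at 0.0600 M d⁻¹, so by the same half-life it had received 0.0466 M, more than the half-split concentration, and the same division gave a share at that moment of 39.0 %. That flask ended with 51.9 % target, all its forms counted, and 45.1 % solvolysis product.

The readings are calculated with constants of no real substance, noise included.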